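The numbers in the tables stem from a simulated flask from invented constants, noise included.

Left-handed and right-handed substrate are mirror images, and the steps through the achiral form treat them alike, so those steps by themselves favour neither hand. Zero on the scale is equal capture, and any excess is counted from there.

common to all: left-handed substrate 0.012 M; right-handed substrate 0.012 M
- amber: partner 0.034 M (fed, over 2.0 h); run made earlier
- red: partner 0.053 M (fed, over 2.0 h); run made earlier
- Sunday's: partner 0.0240 M (fed, over 2.0 h); time 10 h
- Saturday's: partner 0.0240 M (fed, over 4.0 h); time 10 h
- Tuesday's: partner 0.0240 M (fed, over 8.0 h); time 10 h
- Monday's: partner 0.0240 M (fed, over 15 h); time 10 h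

| run | time / h | left-handed product / % | right-handed product / % |
|---|---|---|---|
| amber | 0.667 | 2 | 0 |
| amber | 2.00 | 3 | 0 |
| amber | 3.00 | 10 | 4 |
| amber | 5.00 | 12 | 4 |
| amber | 8.00 | 14 | 9 |
| amber | 10.0 | 18 | 9 |
| amber | 12.0 | 15 | 11 |
| red | 1.00 | 2 | 0 |
| red | 1.33 | 2 | 3 |
| red | 2.00 | 8 | 2 |
| red | 3.00 | 10 | 5 |
| red | 5.00 | 15 | 9 |
| red | 8.00 | 19 | 14 |
| red | 12.0 | 22 | 14 |

(readings scatter by 1.5 percentage points)

1. excess of left-handed product over right-handed product at the end for Sunday's, Saturday's, Tuesday's, Monday's, in this order
2. the course of these numbers from the first flask to the last (falls, then rises / falls all the way / rises all the way / rises, then falls / hardly changes)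

- partner is single-handed; left-handed substrate and right-handed substrate are mirror images of each other, charged as a racemate, each of them at the stated concentration
- what was read earlier has a scatter of 1.5 percentage points, one standard deviation
- steps that have been proposed: partner + left-handed substrate -> left-handed product; partner + right-handed substrate -> right-handed product; left-handed substrate <-> achiral form; right-handed substrate <-> achiral form; achiral form -> waste; achiral form -> side product
- percentages count the whole charge, also what has not yet gone in
- an excess is the difference of the two amounts in percent of their sum
- "hardly changes" means that all values lie within two and a half points (for a concentration: within two and a half percent of the largest)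
- the handed part of partner does not stay in what it makes, so the products of the two hands are mirror images too

Both capture steps see the same partner concentration, so partner cancels in the ratio of their rates. While the two substrates stand level, that ratio is a single number, the handed ratio (the selectivity factor): left-handed product over right-handed product made in the same time. The last 3 readings of the amber and red runs together give the reading 1.56, which is an excess of 21.9%, give or take 3.07%.

Two chemists dispute the row. Ines sees a resolution: the new flasks carry 0.0240 M of partner, about as much as both substrates together, so a quick feed should draw down the left-handed substrate and a slow one should spare it. She points to the same 3 readings: amber, with 0.034 M of partner, gives 23.7%, and red, with 0.053 M, gives 20.4%. She expects a clear rise along the row.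

Tom answers that this gap lies within the scatter, and that amber's products at 12.0 h account for 18.4% of amber's partner. He expects a flat row. My own reckoning agrees with him and puts the row near the excess above.

The forecast takes Tom's side at a higher level, from a selectivity near 1.8 to 1.9 where I read less: 24%, 24.5%, 25%, 26%, hardly changes, since “depletion of the faster hand is slight”.

    partner + left-handed substrate → left-handed product (k = 0.00110 L mol⁻¹ s⁻¹)
    partner + right-handed substrate → right-handed product (k = 6.10 × 10⁻⁴ L mol⁻¹ s⁻¹)
    left-handed substrate ⇌ achiral form (K = 0.470, k = 1.70 × 10⁻⁴ s⁻¹)
    right-handed substrate ⇌ achiral form (K = 0.470, k = 1.70 × 10⁻⁴ s⁻¹)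
    achiral form → waste (k = 2.70 × 10⁻⁴ s⁻¹)
    achiral form → side product (k = 2.80 × 10⁻⁵ s⁻¹)

The flasks give 26.4%, 26.5%, 27.0%, 27.7%: hardly changes, as the forecast said, though Monday's stands 1.3 percentage points above Sunday's, which is the direction Ines argued. At the end of Sunday's flask, left-handed substrate stands at 5.24% and right-handed substrate at 5.64%. Divided by the earlier reading of 1.56, with its scatter, Sunday's 12.4% of left-handed product gives 7.95% of right-handed product, and Sunday's flask holds 7.25%. By the same reading, Monday's 4.39% gives 2.81%, and Monday's flask holds 2.49%.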